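**Strategy.** Everything rests on disconnecting C1–C10 (labdane numbering). The C7 oxygen of ring B lies para to the methyl-bearing quaternary C10, so ring B with C20 can be carried as a 4-methylphenol. Its potassium phenolate is alkylated through the para carbon C10 by the tethered primary iodide at C1. In one operation this closes ring A, creates the C10 quaternary stereocentre under control of the preset C4 centre, and delivers ring B as a cross-conjugated C7 dienone. The precursor is a 3,4,5-trisubstituted phenol: C9 carries the ketal-protected side chain, C10 the methyl, and C5 the quaternary C4 ester arm ending in the C1 iodide.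

Key step: step 10

Remarks before the steps:
- Labdane numbering is used for all bicyclic compounds; α is the face opposite the C20 methyl.
- Assumption: the (R,R) enantiomer of the tetramine base in step 5 is taken to deliver the allyl group to the enediolate face that gives the (2S) acid, by analogy with the parent arylacetic acids; both antipodes of the base are accessible.
- Regiochemistry of the key step: C6, the ring carbon ortho to the oxygen, neighbours the tether carbon C5 just as C10 does and could close an isomeric six-membered ring (a tetralinol after tautomerization). It is therefore treated as a real competitor; the control element is named in step 10.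
- Structure check: 17 (2S) and 19 (1S,4aR) carry C4 and C10 as in the target (C19 and C20 both β).
- The configuration written at C8 in 21 to 25 is the expected one and has no consequence, since C8 becomes trigonal in step 14.

Step 1
Reactants: 1 3,5-dibromo-4-methylphenol
Product: 2 5-(benzyloxy)-1,3-dibromo-2-methylbenzene
Conditions: BnBr, K2CO3, DMF, rt
Reagents that add atoms: benzyl bromide BrCc1ccccc1
Why: Williamson ether synthesis on the phenolate; the benzyl ether should survive the amide bases, TFA, n-BuLi and borane that follow and is removed later by hydrogenolysis without acid or fluoride.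

Step 2
Reactants: 2 5-(benzyloxy)-1,3-dibromo-2-methylbenzene; 3 tert-butyl propanoate
Product: 5 tert-butyl 2-[5-(benzyloxy)-3-bromo-2-methylphenyl]propanoate (racemic), via lithium ester enolate 4 (not isolated)
Conditions: LiN(SiMe3)2 (2.3 equiv), Pd(OAc)2 (3 mol %), 2-dicyclohexylphosphino-2′-(N,N-dimethylamino)biphenyl (6 mol %), toluene, rt; 3 limiting, 2 in twofold excess (remainder recovered)
Reagents that add atoms: lithium bis(trimethylsilyl)amide [Li]N([Si](C)(C)C)[Si](C)(C)C (lithium retained only in 4)
Why: Buchwald–Hartwig-type Pd-catalysed α-arylation of an ester enolate, in which the tert-butyl ester resists Claisen self-condensation, the excess of the symmetrical dibromide holds the coupling at one C–Br bond, and the product, present as its enolate, is deactivated toward a second oxidative addition.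

Step 3
Reactants: 5 tert-butyl 2-[5-(benzyloxy)-3-bromo-2-methylphenyl]propanoate
Product: 6 2-[5-(benzyloxy)-3-bromo-2-methylphenyl]propanoic acid (racemic)
Conditions: TFA, CH2Cl2, 0 °C to rt
Reagents that add atoms: none
Why: acidolysis of the tert-butyl ester with loss of isobutene, placed before the acid-labile dioxolane enters the molecule.

Step 4
Reactants: 6 2-[5-(benzyloxy)-3-bromo-2-methylphenyl]propanoic acid; 7 2-methyl-2-vinyl-1,3-dioxolane
Product: 9 2-{5-(benzyloxy)-2-methyl-3-[2-(2-methyl-1,3-dioxolan-2-yl)ethyl]phenyl}propanoic acid (racemic), via B-alkyl-9-BBN borane 8 (not isolated)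
Conditions: 7, 9-borabicyclo[3.3.1]nonane (9-BBN-H), THF, rt; then 6, [1,1′-bis(diphenylphosphino)ferrocene]PdCl2 (5 mol %), aq. K3PO4, DMF, 60 °C; work-up at pH 5
Reagents that add atoms: 9-borabicyclo[3.3.1]nonane B1C2CCCC1CCC2 (boron and its bicycle retained only in 8)
Why: anti-Markovnikov hydroboration of the vinyl ketal followed by B-alkyl Suzuki–Miyaura coupling at the remaining C–Br bond, which tolerates the carboxylate and installs C11, C12, C13 and C16 with the ketone already protected.

Step 5
Reactants: 9 2-{5-(benzyloxy)-2-methyl-3-[2-(2-methyl-1,3-dioxolan-2-yl)ethyl]phenyl}propanoic acid; 10 allyl bromide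
Product: 12 (2S)-2-{5-(benzyloxy)-2-methyl-3-[2-(2-methyl-1,3-dioxolan-2-yl)ethyl]phenyl}-2-methylpent-4-enoic acid, via dilithium enediolate 11 (not isolated)
Conditions: (R,R)-N,N′-bis[1-phenyl-2-(piperidin-1-yl)ethyl]propane-1,3-diamine (1.05 equiv), n-BuLi (4.0 equiv), THF, 0 °C; then 10, −78 °C; product extracted as carboxylate into aq. NaOH, then pH 5; base recovered
Reagents that add atoms: n-butyllithium [Li]CCCC (lithium retained only in 11)
Why: enantioselective alkylation of a carboxylic acid enediolate held in a mixed aggregate with a chiral dilithium amide (noncovalent auxiliary); the enediolate has no E/Z isomerism, so the facial bias of the aggregate alone should set the quaternary C4 centre as S.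

Step 6
Reactants: 12 (2S)-2-{5-(benzyloxy)-2-methyl-3-[2-(2-methyl-1,3-dioxolan-2-yl)ethyl]phenyl}-2-methylpent-4-enoic acid
Product: 13 methyl (2S)-2-{5-(benzyloxy)-2-methyl-3-[2-(2-methyl-1,3-dioxolan-2-yl)ethyl]phenyl}-2-methylpent-4-enoate
Conditions: MeI, K2CO3, DMF, rt
Reagents that add atoms: iodomethane CI
Why: SN2 O-methylation of the carboxylate, which is insensitive to the hindrance at the quaternary α-carbon and leaves C4 untouched.

Step 7
Reactants: 13 methyl (2S)-2-{5-(benzyloxy)-2-methyl-3-[2-(2-methyl-1,3-dioxolan-2-yl)ethyl]phenyl}-2-methylpent-4-enoate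
Product: 15 methyl (2S)-2-{5-(benzyloxy)-2-methyl-3-[2-(2-methyl-1,3-dioxolan-2-yl)ethyl]phenyl}-5-hydroxy-2-methylpentanoate, via alkyl-9-BBN borane 14 (not isolated)
Conditions: 9-BBN-H, THF, 0 °C to rt; then 30 % H2O2, aq. NaOAc, 0 °C
Reagents that add atoms: 9-borabicyclo[3.3.1]nonane B1C2CCCC1CCC2 (boron retained only in 14); hydrogen peroxide OO
Why: anti-Markovnikov hydroboration–oxidation of the terminal alkene places oxygen on C1, and the acetate-buffered oxidation avoids the alkoxide that would lactonise onto the C19 ester.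

Step 8
Reactants: 15 methyl (2S)-2-{5-(benzyloxy)-2-methyl-3-[2-(2-methyl-1,3-dioxolan-2-yl)ethyl]phenyl}-5-hydroxy-2-methylpentanoate
Product: 16 methyl (2S)-5-hydroxy-2-{5-hydroxy-2-methyl-3-[2-(2-methyl-1,3-dioxolan-2-yl)ethyl]phenyl}-2-methylpentanoate
Conditions: H2 (1 atm), Pd/C (10 %), EtOAc, rt
Reagents that add atoms: none
Why: hydrogenolysis of the benzyl aryl ether under neutral conditions releases the phenol before any alkyl iodide is present and spares ester, ketal and alcohol.

Step 9
Reactants: 16 methyl (2S)-5-hydroxy-2-{5-hydroxy-2-methyl-3-[2-(2-methyl-1,3-dioxolan-2-yl)ethyl]phenyl}-2-methylpentanoate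
Product: 17 methyl (2S)-2-{5-hydroxy-2-methyl-3-[2-(2-methyl-1,3-dioxolan-2-yl)ethyl]phenyl}-5-iodo-2-methylpentanoate
Conditions: PPh3, I2, imidazole, CH2Cl2, 0 °C (phosphine and iodine combined before 16 is added)
Reagents that add atoms: iodine II
Why: Appel-type iodination (Garegg–Samuelsson conditions) converts only the primary aliphatic alcohol, the phenol being inert to the alkoxyphosphonium pathway and the imidazole buffer protecting the ketal.

Step 10
Reactants: 17 methyl (2S)-2-{5-hydroxy-2-methyl-3-[2-(2-methyl-1,3-dioxolan-2-yl)ethyl]phenyl}-5-iodo-2-methylpentanoate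
Product: 19 methyl 13,13-ethylenedioxy-7-oxo-14,15-dinorlabda-5,8-dien-19-oate [methyl (1S,4aR)-1,4a-dimethyl-5-[2-(2-methyl-1,3-dioxolan-2-yl)ethyl]-7-oxo-1,2,3,4,4a,7-hexahydronaphthalene-1-carboxylate], via potassium phenolate 18 (not isolated)
Conditions: KOt-Bu (1.05 equiv), t-BuOH, 0.005 M, 50 °C, slow addition of 17
Reagents that add atoms: potassium tert-butoxide [K+].CC(C)(C)[O-] (potassium retained only in 18)
Why: KOt-Bu deprotonates the phenol and the ambident phenolate 18 displaces the primary iodide at C1 through its para carbon C10 (intramolecular SN2), which dearomatises ring B to the cross-conjugated C7 dienone. The closest known reaction type is the base-mediated intramolecular para-alkylation of phenolates (Winstein–Masamune aryl participation through the ring carbon next to the tether) to fused 4,4-disubstituted cyclohexadienones. Ring A closes in the 6-exo-tet mode. The new stereocentre C10 is controlled by the preset C4 centre: in the chair-like transition state C20 becomes axial on the nascent ring A, and the flat C19 ester takes the axial site syn to it more readily than the C18 methyl, which stays equatorial beside C6–H, so that C19 and C20 should end on the same face (any C10 epimer to be removed by chromatography). The step needs C10 over C6 closure and C- over O-alkylation: closure at C6 would force a C4 substituent to eclipse the C20 methyl in the ring plane, so the C20 methyl and the fully substituted C4 gear the chain onto C10, while O-alkylation is impossible within the molecule and is held back between molecules by high dilution and the hydrogen-bonding solvent. C5 stays trigonal, so no ring-fusion stereochemistry is decided here.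

Step 11
Reactants: 19 methyl 13,13-ethylenedioxy-7-oxo-14,15-dinorlabda-5,8-dien-19-oate
Product: 21 methyl 17-(dimethylamino)-13,13-ethylenedioxy-7-oxo-14,15-dinor-8βH-labd-5-en-19-oate (8α-CH2NMe2 and 9α-H), via silyl dienol ether 20 (not isolated)
Conditions: [(Ph3P)CuH]6 (5 mol %), PhMe2SiH (1.5 equiv), toluene, rt; then Me2N=CH2+ I−, CH2Cl2, rt; aq. NaHCO3
Reagents that add atoms: dimethylphenylsilane C[SiH](C)c1ccccc1 (silicon retained only in 20); dimethylmethyleneiminium iodide C[N+](C)=C.[I-]
Why: CuH-catalysed 1,4-hydrosilylation of the enone (Stryker–Lipshutz conjugate reduction) followed by a Mannich reaction of the silyl dienol ether with Eschenmoser's salt; hydride should go to C9, the less encumbered β-carbon (C5 lies between two quaternary carbons), from the α face opposite the C20 methyl, which sets C9, and the iminium ion then enters C8 regiospecifically, anti to the C9 chain.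

Step 12
Reactants: 21 methyl 17-(dimethylamino)-13,13-ethylenedioxy-7-oxo-14,15-dinor-8βH-labd-5-en-19-oate
Product: 23 methyl 17-(dimethylamino)-13,13-ethylenedioxy-7-oxo-14,15-dinor-8βH-labdan-19-oate (5α-H), via lithium enolate 22 (not isolated)
Conditions: Li (2.5 equiv), NH3 (l), THF, t-BuOH (1.0 equiv), −78 °C; isoprene, then NH4Cl
Reagents that add atoms: lithium [Li] (retained only in 22)
Why: dissolving-metal (Birch-type) reduction of the enone, in which axial protonation of the C5 carbanion opposite C20 and the axial C19 ester gives the trans ring fusion, one equivalent of t-BuOH keeps the ketone masked as its C6–C7 enolate until the quench, and the tertiary amine and the hindered ester should persist at −78 °C.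

Step 13
Reactants: 23 methyl 17-(dimethylamino)-13,13-ethylenedioxy-7-oxo-14,15-dinor-8βH-labdan-19-oate
Product: 24 methyl 17-(dimethylamino)-13,13-ethylenedioxy-7α-hydroxy-14,15-dinor-8βH-labdan-19-oate
Conditions: Li(s-Bu)3BH, THF, −78 °C; aq. NH4Cl (no oxidative work-up)
Reagents that add atoms: none
Why: reduction with a bulky trialkylborohydride, which attacks the cyclohexanone equatorially from the β face and so gives the axial 7α alcohol; it is done while C8 is still saturated, because an α-methylene ketone would undergo conjugate reduction.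

Step 14
Reactants: 24 methyl 17-(dimethylamino)-13,13-ethylenedioxy-7α-hydroxy-14,15-dinor-8βH-labdan-19-oate
Product: 26 methyl 13,13-ethylenedioxy-7α-hydroxy-14,15-dinorlabd-8(17)-en-19-oate, via amine N-oxide 25 (not isolated)
Conditions: mCPBA (1.05 equiv), CH2Cl2, −20 °C; filtration through basic Al2O3; then toluene, 100 °C
Reagents that add atoms: 3-chloroperoxybenzoic acid OOC(=O)c1cccc(Cl)c1 (oxygen retained only in 25)
Why: N-oxidation followed by Cope elimination (syn, five-membered transition state); the only β-hydrogen of the N-oxide sits on C8, so the exocyclic 8(17) alkene forms regiospecifically and the C7 carbinol centre is not touched.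

Step 15
Reactants: 26 methyl 13,13-ethylenedioxy-7α-hydroxy-14,15-dinorlabd-8(17)-en-19-oate
Product: 27 methyl 7α-hydroxy-13-oxo-14,15-dinorlabd-8(17)-en-19-oate
Conditions: AcOH/THF/H2O (3:1:1), 40 °C
Reagents that add atoms: water O
Why: acid-catalysed hydrolysis of the dioxolane, with acetic acid mild enough to leave the axial allylic alcohol and the exocyclic alkene in place.

Step 16
Reactants: 27 methyl 7α-hydroxy-13-oxo-14,15-dinorlabd-8(17)-en-19-oate; 28 triethyl phosphonoacetate
Product: 30 15-ethyl 19-methyl 7α-hydroxylabda-8(17),13E-diene-15,19-dioate, via sodium phosphonate carbanion 29 (not isolated)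
Conditions: 28 (3 equiv), NaH (2.8 equiv), THF, 0 °C; then 27, rt to 50 °C
Reagents that add atoms: sodium hydride [Na+].[H-] (sodium retained only in 29)
Why: Horner–Wadsworth–Emmons olefination of the methyl ketone, expected to favour the E enoate (the Z isomer to be removed by chromatography); the carbanion should not attack the hindered C19 ester and the free C7 hydroxyl is tolerated.

Step 17
Reactants: 30 15-ethyl 19-methyl 7α-hydroxylabda-8(17),13E-diene-15,19-dioate
Product: 31 labda-8(17),13E-diene-7α,15,19-triol
Conditions: i-Bu2AlH (excess), CH2Cl2, −78 °C to rt; aq. potassium sodium tartrate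
Reagents that add atoms: none
Why: aluminium hydride reduction of both esters, 1,2-selective at the enoate so that the 13E alkene is kept, with warming to bring the hindered axial C19 ester to the alcohol.

Step 18
Reactants: 31 labda-8(17),13E-diene-7α,15,19-triol
Product: 32 15-(tert-butyldimethylsilyloxy)labda-8(17),13E-diene-7α,19-diol
Conditions: TBSCl (1.05 equiv), imidazole, CH2Cl2, −20 °C
Reagents that add atoms: tert-butyldimethylsilyl chloride CC(C)(C)[Si](C)(C)Cl
Why: sterically controlled silylation, the unhindered primary allylic C15 hydroxyl reacting ahead of the neopentyl C19 hydroxyl and the secondary axial C7 hydroxyl.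

Step 19
Reactants: 32 15-(tert-butyldimethylsilyloxy)labda-8(17),13E-diene-7α,19-diol
Product: 33 15-(tert-butyldimethylsilyloxy)-7α-hydroxylabda-8(17),13E-dien-19-yl acetate
Conditions: Ac2O (1.2 equiv), pyridine, CH2Cl2, 0 °C
Reagents that add atoms: acetic anhydride CC(=O)OC(C)=O
Why: acylation of the primary C19 hydroxyl in preference to the secondary axial C7 hydroxyl, helped by the limited amount of anhydride, the low temperature and the absence of an acyl-transfer catalyst.

Step 20
Reactants: 33 15-(tert-butyldimethylsilyloxy)-7α-hydroxylabda-8(17),13E-dien-19-yl acetate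
Product: 34 7α,15-dihydroxylabda-8(17),13E-dien-19-yl acetate (CNP0209062.1)
Conditions: Bu4NF, AcOH, THF, 0 °C to rt
Reagents that add atoms: none
Why: fluoride-mediated desilylation buffered with acetic acid, so that no alkoxide forms and the C19 acetate neither cleaves nor migrates.

**Compound list**

1 | 3,5-dibromo-4-methylphenol | Cc1c(Br)cc(O)cc1Br | starting material
2 | 5-(benzyloxy)-1,3-dibromo-2-methylbenzene | Cc1c(Br)cc(OCc2ccccc2)cc1Br | intermediate
3 | tert-butyl propanoate | CCC(=O)OC(C)(C)C | starting material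
4 | lithium enolate of tert-butyl propanoate | CC=C(O[Li])OC(C)(C)C | intermediate (not isolated)
5 | tert-butyl 2-[5-(benzyloxy)-3-bromo-2-methylphenyl]propanoate, racemic | CC(C(=O)OC(C)(C)C)c1cc(OCc2ccccc2)cc(Br)c1C | intermediate
6 | 2-[5-(benzyloxy)-3-bromo-2-methylphenyl]propanoic acid, racemic | CC(C(=O)O)c1cc(OCc2ccccc2)cc(Br)c1C | intermediate
7 | 2-methyl-2-vinyl-1,3-dioxolane | C=CC1(C)OCCO1 | starting material
8 | 9-[2-(2-methyl-1,3-dioxolan-2-yl)ethyl]-9-borabicyclo[3.3.1]nonane | CC1(CCB2C3CCCC2CCC3)OCCO1 | intermediate (not isolated)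
9 | 2-{5-(benzyloxy)-2-methyl-3-[2-(2-methyl-1,3-dioxolan-2-yl)ethyl]phenyl}propanoic acid, racemic | CC(C(=O)O)c1cc(OCc2ccccc2)cc(CCC2(C)OCCO2)c1C | intermediate
10 | allyl bromide (3-bromoprop-1-ene) | C=CCBr | starting material
11 | dilithium enediolate of 9 | [Li]OC(O[Li])=C(C)c1cc(OCc2ccccc2)cc(CCC2(C)OCCO2)c1C | intermediate (not isolated)
12 | (2S)-2-{5-(benzyloxy)-2-methyl-3-[2-(2-methyl-1,3-dioxolan-2-yl)ethyl]phenyl}-2-methylpent-4-enoic acid | C(Oc1cc(CCC2(C)OCCO2)c(C)c(c1)[C@@](C)(C(=O)O)CC=C)c3ccccc3 | intermediate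
13 | methyl (2S)-2-{5-(benzyloxy)-2-methyl-3-[2-(2-methyl-1,3-dioxolan-2-yl)ethyl]phenyl}-2-methylpent-4-enoate | C(Oc1cc(CCC2(C)OCCO2)c(C)c(c1)[C@@](C)(C(=O)OC)CC=C)c3ccccc3 | intermediate
14 | methyl (2S)-2-{5-(benzyloxy)-2-methyl-3-[2-(2-methyl-1,3-dioxolan-2-yl)ethyl]phenyl}-5-(9-borabicyclo[3.3.1]nonan-9-yl)-2-methylpentanoate | C(Oc1cc(CCC2(C)OCCO2)c(C)c(c1)[C@@](C)(C(=O)OC)CCCB4C5CCCC4CCC5)c3ccccc3 | intermediate (not isolated)
15 | methyl (2S)-2-{5-(benzyloxy)-2-methyl-3-[2-(2-methyl-1,3-dioxolan-2-yl)ethyl]phenyl}-5-hydroxy-2-methylpentanoate | C(Oc1cc(CCC2(C)OCCO2)c(C)c(c1)[C@@](C)(C(=O)OC)CCCO)c3ccccc3 | intermediate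
16 | methyl (2S)-5-hydroxy-2-{5-hydroxy-2-methyl-3-[2-(2-methyl-1,3-dioxolan-2-yl)ethyl]phenyl}-2-methylpentanoate | Oc1cc(CCC2(C)OCCO2)c(C)c(c1)[C@@](C)(C(=O)OC)CCCO | intermediate
17 | methyl (2S)-2-{5-hydroxy-2-methyl-3-[2-(2-methyl-1,3-dioxolan-2-yl)ethyl]phenyl}-5-iodo-2-methylpentanoate (key-step precursor) | Oc1cc(CCC2(C)OCCO2)c(C)c(c1)[C@@](C)(C(=O)OC)CCCI | intermediate
18 | potassium phenolate of 17 | [K+].[O-]c1cc(CCC2(C)OCCO2)c(C)c(c1)[C@@](C)(C(=O)OC)CCCI | intermediate (not isolated)
19 | methyl 13,13-ethylenedioxy-7-oxo-14,15-dinorlabda-5,8-dien-19-oate; methyl (1S,4aR)-1,4a-dimethyl-5-[2-(2-methyl-1,3-dioxolan-2-yl)ethyl]-7-oxo-1,2,3,4,4a,7-hexahydronaphthalene-1-carboxylate; C19 ester and C20 both β (key-step product) | O=C1C=C(CCC2(C)OCCO2)[C@@]3(C)CCC[C@](C)(C(=O)OC)C3=C1 | intermediate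
20 | methyl 7-(dimethylphenylsilyloxy)-13,13-ethylenedioxy-14,15-dinorlabda-5,7-dien-19-oate, 9α-H | C[Si](C)(c4ccccc4)OC1=C[C@H](CCC2(C)OCCO2)[C@@]3(C)CCC[C@](C)(C(=O)OC)C3=C1 | intermediate (not isolated)
21 | methyl 17-(dimethylamino)-13,13-ethylenedioxy-7-oxo-14,15-dinor-8βH-labd-5-en-19-oate, 8α-CH2NMe2, 9α-H | O=C1C=C2[C@@](C)(C(=O)OC)CCC[C@]2(C)[C@@H](CCC3(C)OCCO3)[C@@H]1CN(C)C | intermediate
22 | lithium C6–C7 enolate of 23 | [Li]OC1=C[C@H]2[C@@](C)(C(=O)OC)CCC[C@]2(C)[C@@H](CCC3(C)OCCO3)[C@@H]1CN(C)C | intermediate (not isolated)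
23 | methyl 17-(dimethylamino)-13,13-ethylenedioxy-7-oxo-14,15-dinor-8βH-labdan-19-oate, trans-decalin with 5α-H and 9α-H | O=C1C[C@H]2[C@@](C)(C(=O)OC)CCC[C@]2(C)[C@@H](CCC3(C)OCCO3)[C@@H]1CN(C)C | intermediate
24 | methyl 17-(dimethylamino)-13,13-ethylenedioxy-7α-hydroxy-14,15-dinor-8βH-labdan-19-oate | O[C@@H]1C[C@H]2[C@@](C)(C(=O)OC)CCC[C@]2(C)[C@@H](CCC3(C)OCCO3)[C@@H]1CN(C)C | intermediate
25 | N-oxide of 24 | O[C@@H]1C[C@H]2[C@@](C)(C(=O)OC)CCC[C@]2(C)[C@@H](CCC3(C)OCCO3)[C@@H]1C[N+](C)(C)[O-] | intermediate (not isolated)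
26 | methyl 13,13-ethylenedioxy-7α-hydroxy-14,15-dinorlabd-8(17)-en-19-oate | C=C1[C@H](O)C[C@H]2[C@@](C)(C(=O)OC)CCC[C@]2(C)[C@H]1CCC3(C)OCCO3 | intermediate
27 | methyl 7α-hydroxy-13-oxo-14,15-dinorlabd-8(17)-en-19-oate | C=C1[C@H](O)C[C@H]2[C@@](C)(C(=O)OC)CCC[C@]2(C)[C@H]1CCC(C)=O | intermediate
28 | triethyl phosphonoacetate | CCOC(=O)CP(=O)(OCC)OCC | starting material
29 | sodium salt of 28 (phosphonate carbanion) | [Na+].CCOC(=O)[CH-]P(=O)(OCC)OCC | intermediate (not isolated)
30 | 15-ethyl 19-methyl 7α-hydroxylabda-8(17),13E-diene-15,19-dioate | C=C1[C@H](O)C[C@H]2[C@@](C)(C(=O)OC)CCC[C@]2(C)[C@H]1CC/C(C)=C/C(=O)OCC | intermediate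
31 | labda-8(17),13E-diene-7α,15,19-triol | C=C1[C@H](O)C[C@H]2[C@@](C)(CO)CCC[C@]2(C)[C@H]1CC/C(C)=C/CO | intermediate
32 | 15-(tert-butyldimethylsilyloxy)labda-8(17),13E-diene-7α,19-diol | C=C1[C@H](O)C[C@H]2[C@@](C)(CO)CCC[C@]2(C)[C@H]1CC/C(C)=C/CO[Si](C)(C)C(C)(C)C | intermediate
33 | 15-(tert-butyldimethylsilyloxy)-7α-hydroxylabda-8(17),13E-dien-19-yl acetate | C=C1[C@H](O)C[C@H]2[C@@](C)(COC(C)=O)CCC[C@]2(C)[C@H]1CC/C(C)=C/CO[Si](C)(C)C(C)(C)C | intermediate
34 | 7α,15-dihydroxylabda-8(17),13E-dien-19-yl acetate, (4S,5R,7R,9R,10S), CNP0209062.1 | C=C1[C@H](O)C[C@H]2[C@@](C)(COC(C)=O)CCC[C@]2(C)[C@H]1CC/C(C)=C/CO | target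

**Step count and risk**

Total step count: 20. Longest linear sequence: 20 steps (1 to 34); the building blocks 3, 7, 10 and 28 enter directly.

The three steps most likely to fail:

Step 10. Ring closure at C10 may lose to closure at the unsubstituted ortho carbon C6 (followed by rearomatization) or to ether formation between two molecules, and the relay of configuration from C4 to C10 may be weak. The fallback blocks both ortho carbons and sets out from 16. Bromination with N-bromosuccinimide (2.1 equiv, MeCN, 0 °C) at the only two free ring positions would give methyl (2S)-2-{4,6-dibromo-5-hydroxy-2-methyl-3-[2-(2-methyl-1,3-dioxolan-2-yl)ethyl]phenyl}-5-hydroxy-2-methylpentanoate F1. Iodination as in step 9 would give the corresponding 5-iodo ester F2. Its phenolate (KOt-Bu, t-BuOH, dilute) can then close a six-membered ring only through C10, and its oxygen, flanked by two bromines, is a poor partner for etherification; this would give methyl 6,8-dibromo-13,13-ethylenedioxy-7-oxo-14,15-dinorlabda-5,8-dien-19-oate F3. Reduction of the two vinylic C–Br bonds with formate under Pd(PPh3)4 catalysis (HCO2H, Et3N, DMF, 60 °C) comes back to the route at 19.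

Step 11. Hydride transfer to the hindered, fully substituted C9 may be slow, may fail to discriminate between the two enone units or the two faces, and the Mannich trapping of the silyl dienol ether may be incomplete. The fallback separates reduction and C17 introduction and sets out from 19. Heterogeneous hydrogenation (H2, Pd/C, EtOAc) should saturate the less shielded C8=C9 bond from the α face and give methyl 13,13-ethylenedioxy-7-oxo-14,15-dinorlabd-5-en-19-oate F4. Kinetic deprotonation with LiN(i-Pr)2 (THF, −78 °C) can occur only at C8, because both γ positions of this enone are quaternary, and trapping of the lithium dienolate with dimethylmethyleneiminium iodide comes back to the route at 21.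

Step 5. The chiral lithium amide aggregate may discriminate poorly between the enediolate faces, or react sluggishly, with this ortho-substituted, α-branched substrate. The fallback replaces asymmetric induction by resolution and sets out from 9. Methylation (MeI, K2CO3, DMF) would give racemic methyl 2-{5-(benzyloxy)-2-methyl-3-[2-(2-methyl-1,3-dioxolan-2-yl)ethyl]phenyl}propanoate F5. Enolate allylation (LiN(i-Pr)2, THF, −78 °C, then allyl bromide) would give racemic methyl 2-{5-(benzyloxy)-2-methyl-3-[2-(2-methyl-1,3-dioxolan-2-yl)ethyl]phenyl}-2-methylpent-4-enoate F6. Preparative chromatography on a chiral stationary phase then delivers the (2S) enantiomer, which is 13, where the route is rejoined.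

**Further compounds**

F1 | step 10 | methyl (2S)-2-{4,6-dibromo-5-hydroxy-2-methyl-3-[2-(2-methyl-1,3-dioxolan-2-yl)ethyl]phenyl}-5-hydroxy-2-methylpentanoate | Oc1c(Br)c(CCC2(C)OCCO2)c(C)c(c1Br)[C@@](C)(C(=O)OC)CCCO
F2 | step 10 | methyl (2S)-2-{4,6-dibromo-5-hydroxy-2-methyl-3-[2-(2-methyl-1,3-dioxolan-2-yl)ethyl]phenyl}-5-iodo-2-methylpentanoate | Oc1c(Br)c(CCC2(C)OCCO2)c(C)c(c1Br)[C@@](C)(C(=O)OC)CCCI
F3 | step 10 | methyl 6,8-dibromo-13,13-ethylenedioxy-7-oxo-14,15-dinorlabda-5,8-dien-19-oate | O=C1C(Br)=C(CCC2(C)OCCO2)[C@@]3(C)CCC[C@](C)(C(=O)OC)C3=C1Br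
F4 | step 11 | methyl 13,13-ethylenedioxy-7-oxo-14,15-dinorlabd-5-en-19-oate, 9α-H | O=C1C[C@H](CCC2(C)OCCO2)[C@@]3(C)CCC[C@](C)(C(=O)OC)C3=C1
F5 | step 5 | methyl 2-{5-(benzyloxy)-2-methyl-3-[2-(2-methyl-1,3-dioxolan-2-yl)ethyl]phenyl}propanoate, racemic | CC(C(=O)OC)c1cc(OCc2ccccc2)cc(CCC2(C)OCCO2)c1C
F6 | step 5 | methyl 2-{5-(benzyloxy)-2-methyl-3-[2-(2-methyl-1,3-dioxolan-2-yl)ethyl]phenyl}-2-methylpent-4-enoate, racemic | C=CCC(C)(C(=O)OC)c1cc(OCc2ccccc2)cc(CCC2(C)OCCO2)c1C
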